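Ring A carries bromine at C3, C4 and C5 but hydrogen at C6, beside its C1 oxygen, so the C1 oxygen cannot be the director. The plan disconnects the C3–Br and C5–Br bonds together: an amino group parked at C4, whose para carbon C1 is blocked by methoxy, sends two bromines to its flanking carbons in a single operation and is afterwards exchanged for the C4 bromine by a Sandmeyer reaction. The substrate for this step is the intact diaryl ether, ring B already dibrominated around its free hydroxyl and ring A a 4-amino-1-methoxy arene, reached from a nitroguaiacol by SNAr, Baeyer–Villiger oxidation, ring B bromination and nitro reduction.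

Key step: step 5

Remark: ring A is numbered C1 (oxygen that ends as its hydroxyl), C2 (ether oxygen), C3 to C5 (bromines), C6 (hydrogen); ring B is numbered C1' (ether oxygen), C2' (hydroxyl), C3' and C5' (bromines); compounds 1 and 2 are assumed to be purchasable.

Step 1
Reactants: 1 2-methoxy-5-nitrophenol; 2 2-fluorobenzaldehyde
Product: 3 2-(2-methoxy-5-nitrophenoxy)benzaldehyde
Conditions: K2CO3, DMAc, 110 °C
Reagents that add atoms: none
Why: Nucleophilic aromatic substitution (SNAr): the phenoxide of 1 adds at the fluorine-bearing carbon of 2, the ortho formyl group stabilises the Meisenheimer adduct, and loss of fluoride gives the diaryl ether with the nitro group already para to the methoxy group.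

Step 2
Reactants: 3 2-(2-methoxy-5-nitrophenoxy)benzaldehyde
Product: 5 2-(2-methoxy-5-nitrophenoxy)phenol, via aryl formate 4 (not isolated)
Conditions: mCPBA, CH2Cl2, 0 °C to rt; then HCl (cat.), MeOH, rt
Reagents that add atoms: meta-chloroperoxybenzoic acid (mCPBA), O=C(OO)c1cccc(Cl)c1
Why: Baeyer–Villiger oxidation: in the Criegee intermediate the aryl group bearing an ortho oxygen donor should migrate in preference to hydrogen to give formate 4, which acid-catalysed methanolysis cleaves to the phenol, while the nitro, methoxy and diaryl ether groups are inert to both reagents.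

Step 3
Reactants: 5 2-(2-methoxy-5-nitrophenoxy)phenol
Product: 6 2,4-dibromo-6-(2-methoxy-5-nitrophenoxy)phenol
Conditions: Br2 (2.05 equiv), AcOH, rt
Reagents that add atoms: bromine, BrBr
Why: Electrophilic aromatic bromination: the ring B hydroxyl directs bromine to its one free ortho carbon and to its para carbon, while ring A, deactivated by the nitro group (the masked amine), should not react with a stoichiometric charge of bromine at room temperature.

Step 4
Reactants: 6 2,4-dibromo-6-(2-methoxy-5-nitrophenoxy)phenol
Product: 7 2-(5-amino-2-methoxyphenoxy)-4,6-dibromophenol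
Conditions: Fe powder, AcOH, EtOH/H2O, 60 °C
Reagents that add atoms: none
Why: Béchamp-type reduction: stepwise electron transfer from zerovalent iron with protonation by acetic acid takes the nitro group through the nitroso and hydroxylamine stages to the amine, under conditions that do not cleave aryl bromides as catalytic hydrogenation could.

Step 5
Reactants: 7 2-(5-amino-2-methoxyphenoxy)-4,6-dibromophenol
Product: 8 2-(3-amino-2,4-dibromo-6-methoxyphenoxy)-4,6-dibromophenol
Conditions: NBS (2.0 equiv, portionwise), MeCN, 0 °C to rt
Reagents that add atoms: N-bromosuccinimide (NBS), O=C1CCC(=O)N1Br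
Why: Electrophilic aromatic substitution: electrophilic bromine from NBS attacks ring A at the carbons whose arenium ions are stabilised by the lone pair of the C4 nitrogen, and because the para carbon C1 carries the methoxy group only the two ortho carbons C3 and C5 qualify. The closest known reaction type is the ortho,ortho-dibromination of para-substituted anilines such as 4-methoxyaniline, which sets them up for Sandmeyer conversion into 1,2,3-trihaloarenes. No ring is closed and no stereocentre is created. The selectivity needed is C3 and C5 over C6: C5 is also para and C3 ortho to the C2 ether oxygen, so two donors reinforce each other there, whereas C6 is meta to nitrogen and is activated only by the much weaker C1 methoxy group. Ring B should not compete because the carbons ortho and para to its hydroxyl (C3' and C5') already carry bromine, and exactly two equivalents of NBS at low temperature should stop the reaction after the second substitution at the more crowded C3.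

Step 6
Reactants: 8 2-(3-amino-2,4-dibromo-6-methoxyphenoxy)-4,6-dibromophenol
Product: 10 2,4-dibromo-6-(2,3,4-tribromo-6-methoxyphenoxy)phenol, via diazonium bromide 9 (not isolated)
Conditions: NaNO2, 48% aq HBr, AcOH, 0–5 °C; then CuBr, 48% aq HBr, 60 °C
Reagents that add atoms: hydrobromic acid, Br; CuBr, Br[Cu]
Why: Diazotisation followed by the Sandmeyer reaction: electron transfer from CuBr (monovalent copper) to diazonium ion 9 releases N2 and a C4 aryl radical, which takes bromine from the CuBr2 (divalent copper) so formed and regenerates CuBr; the radical sits meta to the ether bridge and so has no intramolecular trap, and the ring B positions open to diazo coupling or nitrosation are blocked by bromine.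

Step 7
Reactants: 10 2,4-dibromo-6-(2,3,4-tribromo-6-methoxyphenoxy)phenol
Product: 11 3,4,5-tribromo-2-(3,5-dibromo-2-hydroxyphenoxy)phenol (target)
Conditions: BBr3 (3 equiv), CH2Cl2, −78 °C to rt; then H2O
Reagents that add atoms: none
Why: Lewis acid-mediated O-demethylation: BBr3 coordinates to the methoxy oxygen and bromide attacks the methyl carbon (SN2), so only the alkyl–oxygen bond breaks, the aryl–O–aryl bridge and the five C–Br bonds stay intact, and aqueous work-up hydrolyses the aryl borate to the free phenol.

Compound list
1 | 2-methoxy-5-nitrophenol | COc1ccc(cc1O)[N+](=O)[O-] | starting material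
2 | 2-fluorobenzaldehyde | O=Cc1ccccc1F | starting material
3 | 2-(2-methoxy-5-nitrophenoxy)benzaldehyde | COc1ccc(cc1Oc1ccccc1C=O)[N+](=O)[O-] | intermediate
4 | 2-(2-methoxy-5-nitrophenoxy)phenyl formate | COc1ccc(cc1Oc1ccccc1OC=O)[N+](=O)[O-] | intermediate (not isolated)
5 | 2-(2-methoxy-5-nitrophenoxy)phenol | COc1ccc(cc1Oc1ccccc1O)[N+](=O)[O-] | intermediate
6 | 2,4-dibromo-6-(2-methoxy-5-nitrophenoxy)phenol | COc1ccc(cc1Oc1cc(Br)cc(Br)c1O)[N+](=O)[O-] | intermediate
7 | 2-(5-amino-2-methoxyphenoxy)-4,6-dibromophenol | COc1ccc(N)cc1Oc1cc(Br)cc(Br)c1O | intermediate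
8 | 2-(3-amino-2,4-dibromo-6-methoxyphenoxy)-4,6-dibromophenol | COc1cc(Br)c(N)c(Br)c1Oc1cc(Br)cc(Br)c1O | intermediate
9 | 2,6-dibromo-3-(3,5-dibromo-2-hydroxyphenoxy)-4-methoxybenzenediazonium bromide | COc1cc(Br)c([N+]#N)c(Br)c1Oc1cc(Br)cc(Br)c1O.[Br-] | intermediate (not isolated)
10 | 2,4-dibromo-6-(2,3,4-tribromo-6-methoxyphenoxy)phenol | COc1cc(Br)c(Br)c(Br)c1Oc1cc(Br)cc(Br)c1O | intermediate
11 | 3,4,5-tribromo-2-(3,5-dibromo-2-hydroxyphenoxy)phenol | Oc1cc(Br)c(Br)c(Br)c1Oc1cc(Br)cc(Br)c1O | target

Total step count: 7. Longest linear sequence: 7 steps (compound 1 to compound 11).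

Steps most likely to fail

Step 5. After the first bromine enters at C5, substitution at C3, wedged between the amino group and the aryloxy group, may lag; reagent could then drift to C6 or oxidise the electron-rich aminoanisole ring. The fallback sets out from compound 2 and comes back at compound 10. It installs the three ring A bromines before the ether exists, with the hydroxyl that later becomes the ether oxygen as director. Guaiacol (2-methoxyphenol, purchased) treated with Br2 (3 equiv) in AcOH should give 2,3,4-tribromo-6-methoxyphenol F1, the hydroxyl directing to its ortho and para carbons and the methoxy group to its para carbon. The phenoxide of F1 would displace fluoride from compound 2 (K2CO3, DMAc, 130 °C) to give 2-(2,3,4-tribromo-6-methoxyphenoxy)benzaldehyde F2. Oxidation with mCPBA would give 2-(2,3,4-tribromo-6-methoxyphenoxy)phenyl formate F3, methanolysed without isolation (HCl cat., MeOH) to 2-(2,3,4-tribromo-6-methoxyphenoxy)phenol F4. Br2 (2 equiv) in AcOH would then brominate ring B ortho and para to its hydroxyl and give compound 10, from which step 7 follows.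

Step 6. Diazotisation of the weakly basic, doubly ortho-brominated amine may be slow in aqueous acid, and the diazonium ion may be lost to hydrolysis or to reduction by hydrogen-atom transfer from the free ring B hydroxyl to the aryl radical. The fallback sets out from compound 8 and comes back at compound 11. MeI and K2CO3 in acetone should methylate only the acidic ring B hydroxyl, the hindered dibromoaniline nitrogen being too weak a nucleophile, to give 2,6-dibromo-3-(3,5-dibromo-2-methoxyphenoxy)-4-methoxyaniline F5. Aprotic diazotisation and bromination with t-BuONO and CuBr2 in MeCN at 60 °C would pass through 2,6-dibromo-3-(3,5-dibromo-2-methoxyphenoxy)-4-methoxybenzenediazonium bromide F6 to 1,2,3-tribromo-4-(3,5-dibromo-2-methoxyphenoxy)-5-methoxybenzene F7. Excess BBr3 in CH2Cl2 would cleave both methyl ethers at once and give compound 11.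

Step 2. In the Criegee intermediate, migration of the formyl hydrogen may compete with aryl migration, because the nitro-substituted aryloxy group is only a modest donor; the material would then end as the carboxylic acid. The fallback sets out from compound 1 and comes back at compound 5, forming the ether bond with the second oxygen already in place. Ullmann-type coupling of compound 1 with 1-(benzyloxy)-2-iodobenzene (CuI, N,N-dimethylglycine, Cs2CO3, dioxane, 100 °C) should give 2-[2-(benzyloxy)phenoxy]-1-methoxy-4-nitrobenzene F8. BCl3 in CH2Cl2 at −78 to 0 °C would remove the benzyl group selectively, leaving the methyl ether and the nitro group, and give compound 5.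

Further compounds
F1 | step 5 | 2,3,4-tribromo-6-methoxyphenol | COc1cc(Br)c(Br)c(Br)c1O
F2 | step 5 | 2-(2,3,4-tribromo-6-methoxyphenoxy)benzaldehyde | COc1cc(Br)c(Br)c(Br)c1Oc1ccccc1C=O
F3 | step 5 | 2-(2,3,4-tribromo-6-methoxyphenoxy)phenyl formate | COc1cc(Br)c(Br)c(Br)c1Oc1ccccc1OC=O
F4 | step 5 | 2-(2,3,4-tribromo-6-methoxyphenoxy)phenol | COc1cc(Br)c(Br)c(Br)c1Oc1ccccc1O
F5 | step 6 | 2,6-dibromo-3-(3,5-dibromo-2-methoxyphenoxy)-4-methoxyaniline | COc1cc(Br)c(N)c(Br)c1Oc1cc(Br)cc(Br)c1OC
F6 | step 6 | 2,6-dibromo-3-(3,5-dibromo-2-methoxyphenoxy)-4-methoxybenzenediazonium bromide | COc1cc(Br)c([N+]#N)c(Br)c1Oc1cc(Br)cc(Br)c1OC.[Br-]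
F7 | step 6 | 1,2,3-tribromo-4-(3,5-dibromo-2-methoxyphenoxy)-5-methoxybenzene | COc1cc(Br)c(Br)c(Br)c1Oc1cc(Br)cc(Br)c1OC
F8 | step 2 | 2-[2-(benzyloxy)phenoxy]-1-methoxy-4-nitrobenzene | COc1ccc(cc1Oc1ccccc1OCc1ccccc1)[N+](=O)[O-]
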